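The six-membered ring is opened at C3–C4. C4 of the cyclohexenone is an allylic carbinol held between the oxirane carbon C5 and the enone β-carbon C3, so this bond is traced back to a C3 alkenyl metal and a C4 aldehyde. A nickel/chromium-mediated intramolecular alkenyl iodide–aldehyde coupling forms the C3–C4 bond, the carbocycle and the C4 stereocentre in one operation. Its substrate is an acyclic oxirane carrying the formyl group on C5 and, on the fully substituted C6, the protected hydroxyfarnesyl chain and a (Z)-β-iodoenone. The oxirane comes from a titanium–tartrate epoxidation of a Z-allylic alcohol assembled by hydrostannation and Stille coupling.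

Key step: step 17

Remark: ring numbering is C1 (C=O), C2 (=CH), C3 (C–CH2OAc), C4 (CHOH), C5 and C6 (oxirane, C6 bearing the chain). The target is read as (4R,5R,6R), with the C4 hydroxyl cis to the oxirane oxygen and an all-E 12-hydroxyfarnesyl chain. "TBDPSO-farnesyl" below means (2E,6E,10E)-12-(tert-butyldiphenylsilyloxy)-3,7,11-trimethyldodeca-2,6,10-trien-1-yl.

Step 1
Reactants: 1 (2E,6E)-farnesol
Product: 2 (2E,6E)-farnesyl acetate
Conditions: Ac2O, pyridine, DMAP (cat.), CH2Cl2, 0 °C to rt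
Reagents that add atoms: acetic anhydride, CC(=O)OC(C)=O
Why: DMAP-catalysed esterification masks the allylic hydroxyl so that it is not oxidised in step 2.

Step 2
Reactants: 2 (2E,6E)-farnesyl acetate
Product: 3 (2E,6E,10E)-12-hydroxy-3,7,11-trimethyldodeca-2,6,10-trienyl acetate
Conditions: SeO2 (cat.), t-BuOOH, salicylic acid (cat.), CH2Cl2, 0 °C to rt, stopped at partial conversion
Reagents that add atoms: tert-butyl hydroperoxide, CC(C)(C)OO (terminal oxidant); selenium dioxide, O=[Se]=O (catalytic oxygen carrier)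
Why: Sharpless–Umbreit allylic hydroxylation (ene reaction, then [2,3]-sigmatropic shift) should pick the E-methyl group of the electron-rich terminal prenyl unit, the C2–C3 alkene being deactivated by the allylic acetate, and so give the (10E)-alcohol.

Step 3
Reactants: 3 (2E,6E,10E)-12-hydroxy-3,7,11-trimethyldodeca-2,6,10-trienyl acetate
Product: 4 (2E,6E,10E)-12-(tert-butyldiphenylsilyloxy)-3,7,11-trimethyldodeca-2,6,10-trienyl acetate
Conditions: TBDPSCl, imidazole, DMF, rt
Reagents that add atoms: tert-butylchlorodiphenylsilane, CC(C)(C)[Si](Cl)(c1ccccc1)c1ccccc1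
Why: Silyl ether formation puts the most acid-stable of the three silyl groups on the chain terminus, which is unmasked last.

Step 4
Reactants: 4 (2E,6E,10E)-12-(tert-butyldiphenylsilyloxy)-3,7,11-trimethyldodeca-2,6,10-trienyl acetate
Product: 5 (2E,6E,10E)-12-(tert-butyldiphenylsilyloxy)-3,7,11-trimethyldodeca-2,6,10-trien-1-ol
Conditions: K2CO3 (cat.), MeOH, 0 °C to rt
Reagents that add atoms: none
Why: Base-catalysed transesterification removes the acetate while the TBDPS ether is inert.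

Step 5
Reactants: 5 (2E,6E,10E)-12-(tert-butyldiphenylsilyloxy)-3,7,11-trimethyldodeca-2,6,10-trien-1-ol
Product: 6 (2E,6E,10E)-1-bromo-12-(tert-butyldiphenylsilyloxy)-3,7,11-trimethyldodeca-2,6,10-triene
Conditions: CBr4, PPh3, CH2Cl2, −20 to 0 °C; used at once
Reagents that add atoms: carbon tetrabromide, BrC(Br)(Br)Br
Why: Appel bromination displaces the oxyphosphonium of the primary allylic alcohol by SN2 at low temperature, without allylic transposition and without touching the silyl ether.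

Step 6
Reactants: 7 but-2-yne-1,4-diol
Product: 8 (E)-2-(tributylstannyl)but-2-ene-1,4-diol
Conditions: Bu3SnH, PdCl2(PPh3)2 (cat.), THF, rt
Reagents that add atoms: tributyltin hydride, CCCC[SnH](CCCC)CCCC
Why: Palladium-catalysed hydrostannation adds H and SnBu3 to the same side of the symmetrical alkyne, which fixes the two hydroxymethyl groups cis and allows only one regioisomer.

Step 7
Reactants: 8 (E)-2-(tributylstannyl)but-2-ene-1,4-diol
Product: 9 (E)-4-(triethylsilyloxy)-2-(tributylstannyl)but-2-en-1-ol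
Conditions: TESCl (1 equiv), imidazole, CH2Cl2, −78 °C
Reagents that add atoms: chlorotriethylsilane, CC[Si](Cl)(CC)CC
Why: Sterically controlled monosilylation should take the C4 hydroxyl, because the hydroxyl next to the Bu3Sn-bearing carbon is shielded; the two ends are differentiated here, where they differ most.

Step 8
Reactants: 9 (E)-4-(triethylsilyloxy)-2-(tributylstannyl)but-2-en-1-ol and 6 (2E,6E,10E)-1-bromo-12-(tert-butyldiphenylsilyloxy)-3,7,11-trimethyldodeca-2,6,10-triene
Product: 10 (Z)-2-(TBDPSO-farnesyl)-4-(triethylsilyloxy)but-2-en-1-ol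
Conditions: Pd2(dba)3 (cat.), AsPh3 (cat.), DMF, rt to 40 °C
Reagents that add atoms: none
Why: Stille cross-coupling: Pd(0) ionises the allylic bromide, the alkenyl group passes from tin to palladium with retention, and reductive elimination at the unsubstituted allyl terminus should give the alkene with both CH2O groups cis and the chain alkenes unchanged.

Step 9
Reactants: 10 (Z)-2-(TBDPSO-farnesyl)-4-(triethylsilyloxy)but-2-en-1-ol
Product: 11 [(2S,3R)-2-(TBDPSO-farnesyl)-3-(triethylsilyloxymethyl)oxiran-2-yl]methanol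
Conditions: Ti(OiPr)4 (cat.), L-(+)-diethyl tartrate (cat.), t-BuOOH, 4 Å MS, CH2Cl2, −20 °C
Reagents that add atoms: tert-butyl hydroperoxide, CC(C)(C)OO
Why: Katsuki–Sharpless asymmetric epoxidation: the titanium–tartrate complex binds the only free allylic hydroxyl and, with the L-(+)-tartrate, should deliver oxygen to the face that gives the (2S,3R)-oxirane, so C5 and C6 are set together with their cis relationship inherited from the Z-alkene, while the three chain alkenes lack a free allylic hydroxyl and stay untouched.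

Step 10
Reactants: 11 [(2S,3R)-2-(TBDPSO-farnesyl)-3-(triethylsilyloxymethyl)oxiran-2-yl]methanol
Product: 12 (2R,3R)-2-(TBDPSO-farnesyl)-3-(triethylsilyloxymethyl)oxirane-2-carbaldehyde
Conditions: TPAP (cat.), NMO, 4 Å MS, CH2Cl2, rt
Reagents that add atoms: none
Why: Ley–Griffith oxidation gives the aldehyde under neutral conditions; its α-carbon is fully substituted, so nothing can epimerise, and oxirane, silyl ethers and alkenes are spared.

Step 11
Reactants: 13 propargyl alcohol
Product: 14 tert-butyldimethyl(prop-2-ynyloxy)silane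
Conditions: TBSCl, imidazole, CH2Cl2, 0 °C to rt
Reagents that add atoms: tert-butylchlorodimethylsilane, CC(C)(C)[Si](C)(C)Cl
Why: Silyl ether formation gives an ether that is a poor leaving group, which matters later for the alkenylchromium species.

Step 12
Reactants: 14 tert-butyldimethyl(prop-2-ynyloxy)silane and 12 (2R,3R)-2-(TBDPSO-farnesyl)-3-(triethylsilyloxymethyl)oxirane-2-carbaldehyde
Product: 16 4-(tert-butyldimethylsilyloxy)-1-[(2S,3R)-2-(TBDPSO-farnesyl)-3-(triethylsilyloxymethyl)oxiran-2-yl]but-2-yn-1-ol (both carbinol epimers), via lithium acetylide 15 (not isolated)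
Conditions: n-BuLi, THF, −78 °C; then 12, −78 °C; H2O quench at −78 °C
Reagents that add atoms: none
Why: Deprotonation gives lithium acetylide 15, which adds to the non-enolisable aldehyde at low temperature (alkynyllithium 1,2-addition); the new carbinol centre is left uncontrolled because step 13 removes it.

Step 13
Reactants: 16 4-(tert-butyldimethylsilyloxy)-1-[(2S,3R)-2-(TBDPSO-farnesyl)-3-(triethylsilyloxymethyl)oxiran-2-yl]but-2-yn-1-ol
Product: 17 4-(tert-butyldimethylsilyloxy)-1-[(2R,3R)-2-(TBDPSO-farnesyl)-3-(triethylsilyloxymethyl)oxiran-2-yl]but-2-yn-1-one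
Conditions: Dess–Martin periodinane, CH2Cl2, 0 °C to rt
Reagents that add atoms: none
Why: Dess–Martin oxidation should convert both propargylic epimers into one ynone under conditions that the oxirane and the three silyl ethers tolerate.

Step 14
Reactants: 17 4-(tert-butyldimethylsilyloxy)-1-[(2R,3R)-2-(TBDPSO-farnesyl)-3-(triethylsilyloxymethyl)oxiran-2-yl]but-2-yn-1-one
Product: 18 (Z)-4-(tert-butyldimethylsilyloxy)-3-iodo-1-[(2R,3R)-2-(TBDPSO-farnesyl)-3-(triethylsilyloxymethyl)oxiran-2-yl]but-2-en-1-one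
Conditions: LiI, AcOH (slight excess), MeCN, 0 °C to rt
Reagents that add atoms: lithium iodide, [Li+].[I-]
Why: Hydroiodination of the ynone (conjugate addition of iodide, then protonation of the allenolate; net anti addition of HI) should place iodine on C3 cis to the acyl group; the mild stoichiometric reagent at low temperature is chosen to spare the oxirane, and any loss of the TES group only anticipates step 15.

Step 15
Reactants: 18 (Z)-4-(tert-butyldimethylsilyloxy)-3-iodo-1-[(2R,3R)-2-(TBDPSO-farnesyl)-3-(triethylsilyloxymethyl)oxiran-2-yl]but-2-en-1-one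
Product: 19 (Z)-4-(tert-butyldimethylsilyloxy)-1-[(2R,3R)-3-(hydroxymethyl)-2-(TBDPSO-farnesyl)oxiran-2-yl]-3-iodobut-2-en-1-one
Conditions: PPTS (cat.), MeOH/CH2Cl2, 0 °C
Reagents that add atoms: none
Why: Acid-catalysed methanolysis should remove the primary TES ether, which is cleaved far faster than the primary TBS and TBDPS ethers.

Step 16
Reactants: 19 (Z)-4-(tert-butyldimethylsilyloxy)-1-[(2R,3R)-3-(hydroxymethyl)-2-(TBDPSO-farnesyl)oxiran-2-yl]-3-iodobut-2-en-1-one
Product: 20 (2S,3R)-3-[(Z)-4-(tert-butyldimethylsilyloxy)-3-iodobut-2-enoyl]-3-(TBDPSO-farnesyl)oxirane-2-carbaldehyde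
Conditions: Dess–Martin periodinane, CH2Cl2, 0 °C; used directly
Reagents that add atoms: none
Why: Dess–Martin oxidation of the primary alcohol should give the aldehyde without touching the iodoenone or the oxirane, and the oxirane C5–H does not enolise under these conditions.

Step 17
Reactants: 20 (2S,3R)-3-[(Z)-4-(tert-butyldimethylsilyloxy)-3-iodobut-2-enoyl]-3-(TBDPSO-farnesyl)oxirane-2-carbaldehyde
Product: 22 (1R,5R,6R)-4-[(tert-butyldimethylsilyloxy)methyl]-5-hydroxy-1-(TBDPSO-farnesyl)-7-oxabicyclo[4.1.0]hept-3-en-2-one, via alkenylchromium(III) species 21 (not isolated)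
Conditions: CrCl2 (excess), NiCl2 (cat.), degassed DMF/THF, rt, high dilution with slow addition of 20; aqueous work-up
Reagents that add atoms: none
Why: Ni(0), formed from NiCl2 by Cr(II), inserts into the activated C3–I bond of 20 and passes the alkenyl group to Cr(III) with retention, giving 21, which adds through C3 to the C4 aldehyde and so forms the C3–C4 bond and the C4 carbinol. The closest known reaction type is the intramolecular Nozaki–Hiyama–Kishi coupling of alkenyl iodides, β-iodoenones included, with aldehydes. The cyclohexenone ring closes in a 6-exo-trig mode at the aldehyde carbonyl, and the C2=C3 double bond ends up inside the ring. The new C4 stereocentre is controlled by the adjacent oxirane carbon C5: in the cyclic transition state the aldehyde is expected to react through the rotamer whose oxygen lies on the side of the oxirane oxygen, where Cr(III) can bridge both oxygens, which places the C4 hydroxyl cis to the oxirane (4R). The step needs attack on the aldehyde only, in the presence of the C1 ketone, the oxirane and two silyl ethers; this rests on the strong aldehyde preference of alkenylchromium reagents, on fast nickel insertion into the electron-poor C–I bond, and on the silyloxy group being too poor a leaving group for β-elimination from 21. Ring closure itself is secured by the Z geometry of the iodoenone and by the cis arrangement of the acyl and formyl groups on the oxirane, which hold C3 next to C4.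

Step 18
Reactants: 22 (1R,5R,6R)-4-[(tert-butyldimethylsilyloxy)methyl]-5-hydroxy-1-(TBDPSO-farnesyl)-7-oxabicyclo[4.1.0]hept-3-en-2-one
Product: 23 (1R,5R,6R)-5-hydroxy-4-(hydroxymethyl)-1-(TBDPSO-farnesyl)-7-oxabicyclo[4.1.0]hept-3-en-2-one
Conditions: CSA (cat.), MeOH/CH2Cl2, 0 °C
Reagents that add atoms: none
Why: Acid-catalysed methanolysis should cleave the primary TBS ether selectively, since the TBDPS ether is much more stable to acid and the electron-poor epoxy enone resists acid-induced opening.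

Step 19
Reactants: 23 (1R,5R,6R)-5-hydroxy-4-(hydroxymethyl)-1-(TBDPSO-farnesyl)-7-oxabicyclo[4.1.0]hept-3-en-2-one
Product: 24 [(1R,5R,6R)-5-hydroxy-2-oxo-1-(TBDPSO-farnesyl)-7-oxabicyclo[4.1.0]hept-3-en-4-yl]methyl acetate
Conditions: AcCl (1 equiv), 2,4,6-collidine, CH2Cl2, −78 °C
Reagents that add atoms: acetyl chloride, CC(Cl)=O
Why: Selective acylation of the primary allylic hydroxyl with acetyl chloride and a hindered pyridine base at low temperature; the secondary C4 hydroxyl, flanked by the oxirane and the ring, should react much more slowly.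

Step 20
Reactants: 24 [(1R,5R,6R)-5-hydroxy-2-oxo-1-(TBDPSO-farnesyl)-7-oxabicyclo[4.1.0]hept-3-en-4-yl]methyl acetate
Product: 25 [(1R,5R,6R)-5-hydroxy-1-[(2E,6E,10E)-12-hydroxy-3,7,11-trimethyldodeca-2,6,10-trienyl]-2-oxo-7-oxabicyclo[4.1.0]hept-3-en-4-yl]methyl acetate (CNP0336169.1)
Conditions: HF·pyridine, pyridine, THF, 0 °C to rt
Reagents that add atoms: none
Why: Fluoride-mediated desilylation with pyridine-buffered HF·pyridine should remove the TBDPS ether; the weakly acidic medium avoids acetate migration or hydrolysis and leaves the epoxy enone intact.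

Compound list
1 | (2E,6E)-farnesol | CC(C)=CCC/C(C)=C/CC/C(C)=C/CO | starting material
2 | (2E,6E)-farnesyl acetate | CC(=O)OC/C=C(\C)CC/C=C(\C)CCC=C(C)C | intermediate
3 | (2E,6E,10E)-12-hydroxy-3,7,11-trimethyldodeca-2,6,10-trienyl acetate | CC(=O)OC/C=C(\C)CC/C=C(\C)CC/C=C(\C)CO | intermediate
4 | (2E,6E,10E)-12-(tert-butyldiphenylsilyloxy)-3,7,11-trimethyldodeca-2,6,10-trienyl acetate | CC(=O)OC/C=C(\C)CC/C=C(\C)CC/C=C(\C)CO[Si](c1ccccc1)(c1ccccc1)C(C)(C)C | intermediate
5 | (2E,6E,10E)-12-(tert-butyldiphenylsilyloxy)-3,7,11-trimethyldodeca-2,6,10-trien-1-ol | OC/C=C(\C)CC/C=C(\C)CC/C=C(\C)CO[Si](c1ccccc1)(c1ccccc1)C(C)(C)C | intermediate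
6 | (2E,6E,10E)-1-bromo-12-(tert-butyldiphenylsilyloxy)-3,7,11-trimethyldodeca-2,6,10-triene | BrC/C=C(\C)CC/C=C(\C)CC/C=C(\C)CO[Si](c1ccccc1)(c1ccccc1)C(C)(C)C | intermediate
7 | but-2-yne-1,4-diol | OCC#CCO | starting material
8 | (E)-2-(tributylstannyl)but-2-ene-1,4-diol (hydroxymethyl groups cis) | OC/C=C(\CO)[Sn](CCCC)(CCCC)CCCC | intermediate
9 | (E)-4-(triethylsilyloxy)-2-(tributylstannyl)but-2-en-1-ol | CC[Si](CC)(CC)OC/C=C(\CO)[Sn](CCCC)(CCCC)CCCC | intermediate
10 | (Z)-2-(TBDPSO-farnesyl)-4-(triethylsilyloxy)but-2-en-1-ol | CC[Si](CC)(CC)OC/C=C(\CO)C/C=C(\C)CC/C=C(\C)CC/C=C(\C)CO[Si](c1ccccc1)(c1ccccc1)C(C)(C)C | intermediate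
11 | [(2S,3R)-2-(TBDPSO-farnesyl)-3-(triethylsilyloxymethyl)oxiran-2-yl]methanol | CC[Si](CC)(CC)OC[C@H]1O[C@@]1(C/C=C(\C)CC/C=C(\C)CC/C=C(\C)CO[Si](c2ccccc2)(c2ccccc2)C(C)(C)C)CO | intermediate
12 | (2R,3R)-2-(TBDPSO-farnesyl)-3-(triethylsilyloxymethyl)oxirane-2-carbaldehyde | CC[Si](CC)(CC)OC[C@H]1O[C@@]1(C/C=C(\C)CC/C=C(\C)CC/C=C(\C)CO[Si](c2ccccc2)(c2ccccc2)C(C)(C)C)C=O | intermediate
13 | propargyl alcohol | C#CCO | starting material
14 | tert-butyldimethyl(prop-2-ynyloxy)silane | C#CCO[Si](C)(C)C(C)(C)C | intermediate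
15 | lithium acetylide of 14 (not isolated) | [Li]C#CCO[Si](C)(C)C(C)(C)C | intermediate
16 | 4-(tert-butyldimethylsilyloxy)-1-[(2S,3R)-2-(TBDPSO-farnesyl)-3-(triethylsilyloxymethyl)oxiran-2-yl]but-2-yn-1-ol, both carbinol epimers | CC[Si](CC)(CC)OC[C@H]1O[C@@]1(C/C=C(\C)CC/C=C(\C)CC/C=C(\C)CO[Si](c2ccccc2)(c2ccccc2)C(C)(C)C)C(O)C#CCO[Si](C)(C)C(C)(C)C | intermediate
17 | 4-(tert-butyldimethylsilyloxy)-1-[(2R,3R)-2-(TBDPSO-farnesyl)-3-(triethylsilyloxymethyl)oxiran-2-yl]but-2-yn-1-one | CC[Si](CC)(CC)OC[C@H]1O[C@@]1(C/C=C(\C)CC/C=C(\C)CC/C=C(\C)CO[Si](c2ccccc2)(c2ccccc2)C(C)(C)C)C(=O)C#CCO[Si](C)(C)C(C)(C)C | intermediate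
18 | (Z)-4-(tert-butyldimethylsilyloxy)-3-iodo-1-[(2R,3R)-2-(TBDPSO-farnesyl)-3-(triethylsilyloxymethyl)oxiran-2-yl]but-2-en-1-one | CC[Si](CC)(CC)OC[C@H]1O[C@@]1(C/C=C(\C)CC/C=C(\C)CC/C=C(\C)CO[Si](c2ccccc2)(c2ccccc2)C(C)(C)C)C(=O)/C=C(\I)CO[Si](C)(C)C(C)(C)C | intermediate
19 | (Z)-4-(tert-butyldimethylsilyloxy)-1-[(2R,3R)-3-(hydroxymethyl)-2-(TBDPSO-farnesyl)oxiran-2-yl]-3-iodobut-2-en-1-one | OC[C@H]1O[C@@]1(C/C=C(\C)CC/C=C(\C)CC/C=C(\C)CO[Si](c2ccccc2)(c2ccccc2)C(C)(C)C)C(=O)/C=C(\I)CO[Si](C)(C)C(C)(C)C | intermediate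
20 | (2S,3R)-3-[(Z)-4-(tert-butyldimethylsilyloxy)-3-iodobut-2-enoyl]-3-(TBDPSO-farnesyl)oxirane-2-carbaldehyde | O=C[C@H]1O[C@@]1(C/C=C(\C)CC/C=C(\C)CC/C=C(\C)CO[Si](c2ccccc2)(c2ccccc2)C(C)(C)C)C(=O)/C=C(\I)CO[Si](C)(C)C(C)(C)C | intermediate
21 | alkenylchromium(III) dichloride derived from 20, Cr in place of I (not isolated) | O=C[C@H]1O[C@@]1(C/C=C(\C)CC/C=C(\C)CC/C=C(\C)CO[Si](c2ccccc2)(c2ccccc2)C(C)(C)C)C(=O)/C=C(\[Cr](Cl)Cl)CO[Si](C)(C)C(C)(C)C | intermediate
22 | (1R,5R,6R)-4-[(tert-butyldimethylsilyloxy)methyl]-5-hydroxy-1-(TBDPSO-farnesyl)-7-oxabicyclo[4.1.0]hept-3-en-2-one | CC(C)(C)[Si](C)(C)OCC1=CC(=O)[C@]2(C/C=C(\C)CC/C=C(\C)CC/C=C(\C)CO[Si](c3ccccc3)(c3ccccc3)C(C)(C)C)O[C@@H]2[C@@H]1O | intermediate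
23 | (1R,5R,6R)-5-hydroxy-4-(hydroxymethyl)-1-(TBDPSO-farnesyl)-7-oxabicyclo[4.1.0]hept-3-en-2-one | OCC1=CC(=O)[C@]2(C/C=C(\C)CC/C=C(\C)CC/C=C(\C)CO[Si](c3ccccc3)(c3ccccc3)C(C)(C)C)O[C@@H]2[C@@H]1O | intermediate
24 | [(1R,5R,6R)-5-hydroxy-2-oxo-1-(TBDPSO-farnesyl)-7-oxabicyclo[4.1.0]hept-3-en-4-yl]methyl acetate | CC(=O)OCC1=CC(=O)[C@]2(C/C=C(\C)CC/C=C(\C)CC/C=C(\C)CO[Si](c3ccccc3)(c3ccccc3)C(C)(C)C)O[C@@H]2[C@@H]1O | intermediate
25 | [(1R,5R,6R)-5-hydroxy-1-[(2E,6E,10E)-12-hydroxy-3,7,11-trimethyldodeca-2,6,10-trienyl]-2-oxo-7-oxabicyclo[4.1.0]hept-3-en-4-yl]methyl acetate | CC(=O)OCC1=CC(=O)[C@]2(C/C=C(\C)CC/C=C(\C)CC/C=C(\C)CO)O[C@@H]2[C@@H]1O | target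

Total step count: 20. Longest linear sequence: 17 steps (steps 1–5, 8–10 and 12–20, from farnesol).

Steps most likely to fail

Step 17. The aldehyde may be attacked on the face that leaves the C4 hydroxyl trans to the oxirane; in addition, chromium(II) may slowly reduce the epoxy ketone if ring closure is sluggish, which the slow addition at high dilution is meant to limit. The fallback sets C4 by displacement instead of by facial selectivity. It sets out from 20, which is cyclised as in step 17 to the C4-epimeric alcohol (1R,5S,6R)-4-[(tert-butyldimethylsilyloxy)methyl]-5-hydroxy-1-(TBDPSO-farnesyl)-7-oxabicyclo[4.1.0]hept-3-en-2-one F1. A Mitsunobu reaction (PPh3, DIAD, 4-nitrobenzoic acid, THF, 0 °C to rt) should invert C4 by SN2 displacement; attack at C2 is disfavoured because it is the α-carbon of the enone. This gives the (1R,5R,6R) 4-nitrobenzoate F2. Brief methanolysis (K2CO3, MeOH, 0 °C) releases the alcohol and comes back to the route at 22.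

Step 8. Transfer of the α-branched alkenyl group from tin to palladium may be slow, so that protodestannylation, homocoupling or coupling at the wrong allyl terminus competes. The fallback builds the trisubstituted alkene by olefination and sets out from bromide 6. Alkylation of methyl bis(2,2,2-trifluoroethyl)phosphonoacetate with 6 (NaH, THF/DMF) gives methyl 2-[bis(2,2,2-trifluoroethoxy)phosphoryl]-2-(TBDPSO-farnesyl)acetate F3. Commercial (Z)-but-2-ene-1,4-diol is silylated (TESCl, imidazole) to (Z)-1,4-bis(triethylsilyloxy)but-2-ene F4 and ozonised (O3, CH2Cl2, −78 °C; Me2S) to 2-(triethylsilyloxy)acetaldehyde F5. Still–Gennari olefination of F3 and F5 (KHMDS, 18-crown-6, THF, −78 °C) should give methyl (Z)-2-(TBDPSO-farnesyl)-4-(triethylsilyloxy)but-2-enoate F6, with the ester cis to the CH2OTES group. Reduction with DIBAL-H (CH2Cl2, −78 °C) comes back to the route at 10.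

Step 9. A Z-configured, 2-substituted allylic alcohol belongs to the slower substrate class for the titanium–tartrate system, so turnover may stall and enantioselectivity may erode. The fallback epoxidises the same alkene from its other hydroxyl, as a 3,3-disubstituted allylic alcohol, and sets out from 10. Acetylation (Ac2O, pyridine, DMAP) gives (Z)-2-(TBDPSO-farnesyl)-4-(triethylsilyloxy)but-2-enyl acetate F7. Removal of the TES ether (PPTS, MeOH, 0 °C) gives (Z)-4-hydroxy-2-(TBDPSO-farnesyl)but-2-enyl acetate F8. Katsuki–Sharpless epoxidation, now with D-(−)-diethyl tartrate because the directing hydroxyl sits on the other alkene carbon, should give [(2S,3R)-3-(hydroxymethyl)-2-(TBDPSO-farnesyl)oxiran-2-yl]methyl acetate F9, with the same absolute configuration at both oxirane carbons as 11. Silylation (TESCl, imidazole) gives [(2S,3R)-2-(TBDPSO-farnesyl)-3-(triethylsilyloxymethyl)oxiran-2-yl]methyl acetate F10. Methanolysis of the acetate (K2CO3, MeOH, 0 °C) comes back to the route at 11.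

Further compounds
F1 | step 17 | (1R,5S,6R)-4-[(tert-butyldimethylsilyloxy)methyl]-5-hydroxy-1-(TBDPSO-farnesyl)-7-oxabicyclo[4.1.0]hept-3-en-2-one | CC(C)(C)[Si](C)(C)OCC1=CC(=O)[C@]2(C/C=C(\C)CC/C=C(\C)CC/C=C(\C)CO[Si](c3ccccc3)(c3ccccc3)C(C)(C)C)O[C@@H]2[C@H]1O
F2 | step 17 | (1R,5R,6R)-4-[(tert-butyldimethylsilyloxy)methyl]-2-oxo-1-(TBDPSO-farnesyl)-7-oxabicyclo[4.1.0]hept-3-en-5-yl 4-nitrobenzoate | CC(C)(C)[Si](C)(C)OCC1=CC(=O)[C@]2(C/C=C(\C)CC/C=C(\C)CC/C=C(\C)CO[Si](c3ccccc3)(c3ccccc3)C(C)(C)C)O[C@@H]2[C@@H]1OC(=O)c4ccc(cc4)[N+](=O)[O-]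
F3 | step 8 | methyl 2-[bis(2,2,2-trifluoroethoxy)phosphoryl]-2-(TBDPSO-farnesyl)acetate | COC(=O)C(C/C=C(\C)CC/C=C(\C)CC/C=C(\C)CO[Si](c1ccccc1)(c1ccccc1)C(C)(C)C)P(=O)(OCC(F)(F)F)OCC(F)(F)F
F4 | step 8 | (Z)-1,4-bis(triethylsilyloxy)but-2-ene | CC[Si](CC)(CC)OC/C=C\CO[Si](CC)(CC)CC
F5 | step 8 | 2-(triethylsilyloxy)acetaldehyde | CC[Si](CC)(CC)OCC=O
F6 | step 8 | methyl (Z)-2-(TBDPSO-farnesyl)-4-(triethylsilyloxy)but-2-enoate | CC[Si](CC)(CC)OC/C=C(\C(=O)OC)C/C=C(\C)CC/C=C(\C)CC/C=C(\C)CO[Si](c1ccccc1)(c1ccccc1)C(C)(C)C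
F7 | step 9 | (Z)-2-(TBDPSO-farnesyl)-4-(triethylsilyloxy)but-2-enyl acetate | CC[Si](CC)(CC)OC/C=C(\COC(C)=O)C/C=C(\C)CC/C=C(\C)CC/C=C(\C)CO[Si](c1ccccc1)(c1ccccc1)C(C)(C)C
F8 | step 9 | (Z)-4-hydroxy-2-(TBDPSO-farnesyl)but-2-enyl acetate | OC/C=C(\COC(C)=O)C/C=C(\C)CC/C=C(\C)CC/C=C(\C)CO[Si](c1ccccc1)(c1ccccc1)C(C)(C)C
F9 | step 9 | [(2S,3R)-3-(hydroxymethyl)-2-(TBDPSO-farnesyl)oxiran-2-yl]methyl acetate | OC[C@H]1O[C@@]1(C/C=C(\C)CC/C=C(\C)CC/C=C(\C)CO[Si](c2ccccc2)(c2ccccc2)C(C)(C)C)COC(C)=O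
F10 | step 9 | [(2S,3R)-2-(TBDPSO-farnesyl)-3-(triethylsilyloxymethyl)oxiran-2-yl]methyl acetate | CC[Si](CC)(CC)OC[C@H]1O[C@@]1(C/C=C(\C)CC/C=C(\C)CC/C=C(\C)CO[Si](c2ccccc2)(c2ccccc2)C(C)(C)C)COC(C)=O
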